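**Retrosynthetic overview**

- The ten-membered carbocycle is the only ring that is built. It is closed last, by ring-closing metathesis at the C3=C4 trisubstituted Z-alkene (target numbering, ester carbon = C1); the arene is bought as vanillin.
- The vanillate ester and the C9 carbinol are made together in one Evans–Tishchenko reaction of an acyclic β-hydroxy (Z)-enone with silyl-protected vanillin. The aldehyde becomes the ester and supplies the hydride, so no esterification and no diol differentiation is needed.
- The β-hydroxy enone comes from a β-hydroxy aldehyde and a (Z)-alkenyl iodide (propyne carbocupration) by Nozaki–Hiyama–Kishi coupling and allylic oxidation.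
- The β-hydroxy aldehyde comes from prochiral 2-isopropylpropane-1,3-diol. One iridium-catalysed C–H methallylation differentiates its two enantiotopic CH2OH groups and sets both C1 and C10.

Assumption: the target is the (Z,Z)-diene with 1R,9R,10S configuration exactly as the SMILES is written; 2-(propan-2-yl)propane-1,3-diol and but-3-enylmagnesium bromide solution are taken as purchasable.

**Route**

Step 1
Reactants: 1 2-(propan-2-yl)propane-1,3-diol; 2 3-chloro-2-methylprop-1-ene (methallyl chloride)
Product: 4 (2S,3R)-5-methyl-2-(propan-2-yl)hex-5-ene-1,3-diol, via (2S)-2-(hydroxymethyl)-3-methylbutanal 3 (not isolated)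
Conditions: [Ir(cod)Cl]2 (2.5 mol%), (R)-SEGPHOS (5 mol%), 4-cyano-3-nitrobenzoic acid (10 mol%), Cs2CO3 (1.2 equiv), 1 (3 equiv, excess recovered), THF, 70 °C
Reagents that add atoms: none
Why: Proposed new method: the cyclometallated iridium C,O-benzoate dehydrogenates either enantiotopic CH2OH of 1 reversibly to the hydroxy aldehyde, the chiral trivalent iridium 2-methylallyl complex adds to one carbonyl face through a closed chair transition state (catalyst control, C3 = R), and the aldehyde enantiomer 3 for which that face is also the Felkin face (isopropyl anti to the incoming allyl group) reacts faster, so C2 is set as S with the new hydroxyl anti to isopropyl; the closest known reactions are the Krische transfer-hydrogenative enantioselective methallylation of primary alcohols with methallyl chloride and the catalyst-controlled allylation and crotylation of propane-1,3-diol and 2-methylpropane-1,3-diol; the ligand antipode is assigned by analogy and is the one that gives the 3R carbinol, and the ratio of the two C2 diastereomers is the open question.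

Step 2
Reactants: 4 (2S,3R)-5-methyl-2-(propan-2-yl)hex-5-ene-1,3-diol
Product: 5 (2R,3R)-3-hydroxy-5-methyl-2-(propan-2-yl)hex-5-enal
Conditions: TEMPO (10 mol%), PhI(OAc)2 (1.1 equiv), CH2Cl2, 0 °C to rt; used crude
Reagents that add atoms: none
Why: The nitroxyl-catalysed oxidation (Piancatelli–Margarita) oxidises only the primary alcohol of a 1,3-diol and stops at the aldehyde under near-neutral conditions, so the alkene, the secondary alcohol and the α-stereocentre are untouched (the descriptor at C2 changes only because of priorities).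

Step 3
Reactants: 6 but-3-en-1-ylmagnesium bromide; 7 propyne
Product: 10 (1Z)-1-iodo-2-methylhexa-1,5-diene, via but-3-enylcopper 8 (not isolated), via (1Z)-2-methylhexa-1,5-dienylcopper 9 (not isolated)
Conditions: CuBr·SMe2 (1 equiv), Et2O/Me2S, −45 °C; 7 (excess), −25 °C; then I2, THF, −50 to 0 °C
Reagents that add atoms: iodine (I2), SMILES II
Why: Normant carbocupration adds the alkyl group and copper syn across the terminal alkyne with copper on the terminal carbon, and iodinolysis goes with retention, so the butenyl chain and iodine end up cis (Z).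

Step 4
Reactants: 5 (2R,3R)-3-hydroxy-5-methyl-2-(propan-2-yl)hex-5-enal; 10 (1Z)-1-iodo-2-methylhexa-1,5-diene
Product: 12 (5Z,7RS,8R,9R)-5,11-dimethyl-8-(propan-2-yl)dodeca-1,5,11-triene-7,9-diol (both C7 epimers), via alkenylchromium dichloride 11 (not isolated)
Conditions: CrCl2 (6 equiv), NiCl2 (2 mol%), DMSO, rt; aq NH4Cl
Reagents that add atoms: none
Why: The Nozaki–Hiyama–Kishi coupling is aldehyde-selective, non-basic (no epimerisation or retro-aldol of the β-hydroxy aldehyde), tolerates the free hydroxyl and keeps the alkenyl geometry; the new carbinol is formed as a mixture that is erased in step 5.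

Step 5
Reactants: 12 (5Z,7RS,8R,9R)-5,11-dimethyl-8-(propan-2-yl)dodeca-1,5,11-triene-7,9-diol
Product: 13 (4R,5R,7Z)-4-hydroxy-2,8-dimethyl-5-(propan-2-yl)dodeca-1,7,11-trien-6-one
Conditions: MnO2 (20 equiv), CH2Cl2, rt
Reagents that add atoms: none
Why: Allylic oxidation with MnO2 converts only the allylic carbinol into the (Z)-enone and leaves the homoallylic secondary alcohol alone, giving the anti β-hydroxy ketone needed for step 7.

Step 6
Reactants: 14 vanillin (4-hydroxy-3-methoxybenzaldehyde)
Product: 15 4-[(tert-butyldimethylsilyl)oxy]-3-methoxybenzaldehyde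
Conditions: TBSCl (1.1 equiv), imidazole (1.5 equiv), DMF, rt
Reagents that add atoms: tert-butyldimethylsilyl chloride (TBSCl), SMILES CC(C)(C)[Si](C)(C)Cl
Why: Standard phenol silylation masks the acidic phenol, which would otherwise quench the samarium alkoxide catalyst of step 7.

Step 7
Reactants: 13 (4R,5R,7Z)-4-hydroxy-2,8-dimethyl-5-(propan-2-yl)dodeca-1,7,11-trien-6-one; 15 4-[(tert-butyldimethylsilyl)oxy]-3-methoxybenzaldehyde
Product: 17 (4R,5S,6R,7Z)-6-hydroxy-2,8-dimethyl-5-(propan-2-yl)dodeca-1,7,11-trien-4-yl 4-hydroxy-3-methoxybenzoate, via its aryl tert-butyldimethylsilyl ether 16 (not isolated)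
Conditions: SmI2 (30 mol%), 15 (4 equiv), THF, −10 °C; then KHF2 (excess), MeOH, rt
Reagents that add atoms: none
Why: In the Evans–Tishchenko reaction the samarium-bound hemiacetal formed from the C4 hydroxyl and the aryl aldehyde delivers its hydride intramolecularly to the ketone through a six-membered chair chelate, which gives the 1,3-anti carbinol (6R) and leaves the aldehyde as the C4 ester, so acylation is regiospecific; KHF2 in methanol then cleaves only the phenolic silyl ether.

Step 8
Reactants: 17 (4R,5S,6R,7Z)-6-hydroxy-2,8-dimethyl-5-(propan-2-yl)dodeca-1,7,11-trien-4-yl 4-hydroxy-3-methoxybenzoate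
Product: 18 (1R,3Z,7Z,9R,10S)-9-hydroxy-3,7-dimethyl-10-(propan-2-yl)cyclodeca-3,7-dien-1-yl 4-hydroxy-3-methoxybenzoate (target)
Conditions: second-generation Hoveyda–Grubbs catalyst (10 mol%), 1,4-benzoquinone (20 mol%), toluene (1 mM), 80 °C
Reagents that add atoms: none
Why: Ring-closing metathesis between the monosubstituted and the 1,1-disubstituted alkene (the hindered trisubstituted allylic alkene is inert) closes the ten-membered ring at high dilution, and the new trisubstituted alkene is expected Z because a cis double bond is about 3 kcal/mol less strained than a trans one in a cyclodecene; no stereocentre is touched.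

**Compound list**

1 | 2-(propan-2-yl)propane-1,3-diol | CC(C)C(CO)CO | starting material
2 | 3-chloro-2-methylprop-1-ene | C=C(C)CCl | starting material
3 | (2S)-2-(hydroxymethyl)-3-methylbutanal | O=C[C@@H](C(C)C)CO | intermediate (not isolated)
4 | (2S,3R)-5-methyl-2-(propan-2-yl)hex-5-ene-1,3-diol | O[C@H](CC(C)=C)[C@@H](C(C)C)CO | intermediate
5 | (2R,3R)-3-hydroxy-5-methyl-2-(propan-2-yl)hex-5-enal | O[C@H](CC(C)=C)[C@@H](C(C)C)C=O | intermediate
6 | but-3-en-1-ylmagnesium bromide | C=CCC[Mg]Br | starting material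
7 | propyne | CC#C | starting material
8 | but-3-en-1-ylcopper | C=CCC[Cu] | intermediate (not isolated)
9 | [(1Z)-2-methylhexa-1,5-dien-1-yl]copper | [Cu]/C=C(/C)CCC=C | intermediate (not isolated)
10 | (1Z)-1-iodo-2-methylhexa-1,5-diene | I/C=C(/C)CCC=C | intermediate
11 | [(1Z)-2-methylhexa-1,5-dien-1-yl]chromium dichloride | Cl[Cr](Cl)/C=C(/C)CCC=C | intermediate (not isolated)
12 | (5Z,7RS,8R,9R)-5,11-dimethyl-8-(propan-2-yl)dodeca-1,5,11-triene-7,9-diol | O[C@H](CC(C)=C)[C@@H](C(C)C)C(O)/C=C(/C)CCC=C | intermediate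
13 | (4R,5R,7Z)-4-hydroxy-2,8-dimethyl-5-(propan-2-yl)dodeca-1,7,11-trien-6-one | O[C@H](CC(C)=C)[C@@H](C(C)C)C(=O)/C=C(/C)CCC=C | intermediate
14 | vanillin | COc1cc(C=O)ccc1O | starting material
15 | 4-[(tert-butyldimethylsilyl)oxy]-3-methoxybenzaldehyde | COc1cc(C=O)ccc1O[Si](C)(C)C(C)(C)C | intermediate
16 | (4R,5S,6R,7Z)-6-hydroxy-2,8-dimethyl-5-(propan-2-yl)dodeca-1,7,11-trien-4-yl 4-[(tert-butyldimethylsilyl)oxy]-3-methoxybenzoate | COc1cc(C(=O)O[C@H](CC(C)=C)[C@@H](C(C)C)[C@H](O)/C=C(/C)CCC=C)ccc1O[Si](C)(C)C(C)(C)C | intermediate (not isolated)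
17 | (4R,5S,6R,7Z)-6-hydroxy-2,8-dimethyl-5-(propan-2-yl)dodeca-1,7,11-trien-4-yl 4-hydroxy-3-methoxybenzoate | COc1cc(C(=O)O[C@H](CC(C)=C)[C@@H](C(C)C)[C@H](O)/C=C(/C)CCC=C)ccc1O | intermediate
18 | (1R,3Z,7Z,9R,10S)-9-hydroxy-3,7-dimethyl-10-(propan-2-yl)cyclodeca-3,7-dien-1-yl 4-hydroxy-3-methoxybenzoate | COc1cc(C(=O)O[C@@H]2C/C(C)=C\CC/C(C)=C\[C@@H](O)[C@@H]2C(C)C)ccc1O | target

**Step count and risks**

Total steps: 8. Longest linear sequence: 6 (steps 1, 2, 4, 5, 7, 8).

Steps most likely to fail:

Step 1 (which CH2OH group reacts, hence the C2/C3 diastereomer ratio, and over-allylation). The fallback sets out from 1 and returns at 4. Lipase-catalysed mono-acetylation of 1 (Pseudomonas fluorescens lipase, vinyl acetate) gives (2R)-2-(hydroxymethyl)-3-methylbutyl acetate F1. Dess–Martin oxidation gives (2S)-2-formyl-3-methylbutyl acetate F2. Reagent-controlled Brown methallylation with B-(2-methylallyl)diisopinocampheylborane (the antipode matched with the Felkin preference) gives (2S,3R)-3-hydroxy-5-methyl-2-(propan-2-yl)hex-5-en-1-yl acetate F3. K2CO3 in MeOH removes the acetate and gives 4.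

Step 7 (slow hydride transfer from an electron-rich aryl aldehyde to an enone, retro-aldol, or 1,3-acyl shift). The fallback sets out from 13 and returns at 17. Acylation of the C4 hydroxyl with 4-acetoxy-3-methoxybenzoyl chloride (pyridine, catalytic DMAP, −20 °C) gives (4R,5R,7Z)-2,8-dimethyl-6-oxo-5-(propan-2-yl)dodeca-1,7,11-trien-4-yl 4-(acetyloxy)-3-methoxybenzoate F4. Reagent-controlled oxazaborolidine (CBS)/catecholborane 1,2-reduction of the enone, with the catalyst antipode that gives 6R, leads to (4R,5S,6R,7Z)-6-hydroxy-2,8-dimethyl-5-(propan-2-yl)dodeca-1,7,11-trien-4-yl 4-(acetyloxy)-3-methoxybenzoate F5. Pyrrolidine in CH2Cl2 at 0 °C cleaves only the aryl acetate and gives 17.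

Step 8 (oligomerisation, or E geometry at the new alkene in a ten-membered ring). The fallback sets out from 13 and returns at 18, closing the ring before the reduction. Metathesis of the hydrogen-bonded β-hydroxy enone 13 under the same catalyst gives (2Z,6Z,9R,10R)-9-hydroxy-3,7-dimethyl-10-(propan-2-yl)cyclodeca-2,6-dien-1-one F6. Evans–Tishchenko reaction of F6 with 15 (SmI2 catalyst) gives (1R,3Z,7Z,9R,10S)-9-hydroxy-3,7-dimethyl-10-(propan-2-yl)cyclodeca-3,7-dien-1-yl 4-[(tert-butyldimethylsilyl)oxy]-3-methoxybenzoate F7, which KHF2 in MeOH converts in the same flask into 18.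

**Further compounds**

F1 | step 1 | (2R)-2-(hydroxymethyl)-3-methylbutyl acetate | OC[C@@H](C(C)C)COC(C)=O
F2 | step 1 | (2S)-2-formyl-3-methylbutyl acetate | O=C[C@@H](C(C)C)COC(C)=O
F3 | step 1 | (2S,3R)-3-hydroxy-5-methyl-2-(propan-2-yl)hex-5-en-1-yl acetate | O[C@H](CC(C)=C)[C@@H](C(C)C)COC(C)=O
F4 | step 7 | (4R,5R,7Z)-2,8-dimethyl-6-oxo-5-(propan-2-yl)dodeca-1,7,11-trien-4-yl 4-(acetyloxy)-3-methoxybenzoate | COc1cc(C(=O)O[C@H](CC(C)=C)[C@@H](C(C)C)C(=O)/C=C(/C)CCC=C)ccc1OC(C)=O
F5 | step 7 | (4R,5S,6R,7Z)-6-hydroxy-2,8-dimethyl-5-(propan-2-yl)dodeca-1,7,11-trien-4-yl 4-(acetyloxy)-3-methoxybenzoate | COc1cc(C(=O)O[C@H](CC(C)=C)[C@@H](C(C)C)[C@H](O)/C=C(/C)CCC=C)ccc1OC(C)=O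
F6 | step 8 | (2Z,6Z,9R,10R)-9-hydroxy-3,7-dimethyl-10-(propan-2-yl)cyclodeca-2,6-dien-1-one | O[C@@H]1C/C(C)=C\CC/C(C)=C\C(=O)[C@@H]1C(C)C
F7 | step 8 | (1R,3Z,7Z,9R,10S)-9-hydroxy-3,7-dimethyl-10-(propan-2-yl)cyclodeca-3,7-dien-1-yl 4-[(tert-butyldimethylsilyl)oxy]-3-methoxybenzoate | COc1cc(C(=O)O[C@@H]2C/C(C)=C\CC/C(C)=C\[C@@H](O)[C@@H]2C(C)C)ccc1O[Si](C)(C)C(C)(C)C
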